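**Structural features**

Petalostemumol G (16) is 8,2',6'-triprenylquercetin. Ring A (C4a, C5–C8, C8a; OH at C5 and C7, prenyl at C8) is fused to ring C (O1, C2–C4; a 3-hydroxy-4-pyranone), and ring C carries ring B through the C2–C1' bond. Ring B is pentasubstituted: prenyl groups at C2' and C6' flank C1', a catechol occupies C3'/C4', and only C5' bears hydrogen. There is no stereocentre, and each alkene ends in two methyl groups, so no configuration has to be set. The fragile groups are the three prenyl chains, the oxidisable catechol and the enolic 3-OH; the chains at C8 and C2' sit ortho to O7 and O3' and close to chromans under acid, and all three are attacked by electrophilic oxidants and halogens. The rings are ordinary and the real difficulty is connectivity: the C2–C1' axis is shielded on both faces by the C2' and C6' chains, so closing O1–C2 or coupling at C2–C1' with these chains in place is hindered, and C8 must be told from C6 and C2'/C6' from C5'. The key step exploits a positional coincidence: C8 is para to O5 in ring A, C6' is para to O3' in ring B, and C2' is ortho to O3', so every prenylated carbon lies within one or two [3,3] shifts of only two oxygens. These two oxygens (the chelated O5–H and the meta-placed O3'–H) are also the two least acidic hydroxyls of the core, so O3, O7 and O4' can be masked together. In one sentence, the route is a concurrent double Claisen–Cope relay on the 5,3'-bis(prenyl ether) 9, which does not describe the chalcone and oxidative cyclisation route that is usually drawn first.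

**Logic of the disconnections**

16 to 15. The three acetal O–CH2 bonds at O3, O7 and O4' are cut. These oxygens must stay silent while O5 and O3' act as docks for the prenyl groups. The skeleton is not simplified, but all exposure to acid is confined to one last step. The forward cleavage must be mild enough for prenyl chains that stand next to O7 and O3'.

15 to 9 (key disconnection). The C8–CH2 and C6'–CH2 bonds are cut, and each CH2 is reattached to the oxygen para to it (O5 and O3').
- Two hindered aryl–carbon bonds become two plain aryl ether bonds.
- The doubly flanked C2–C1' axis relaxes to a singly flanked one.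
- The choices C8 over C6 and C6' over C5' are encoded in the position of an oxygen instead of depending on a reagent.
- In the forward step each arm must pass through two consecutive [3,3] shifts in one operation, the second shift must outrun enolisation in ring A, and the ethers must not fragment.

9 to 8. The O5–CH2 and O3'–CH2 bonds are cut. In 8 these are the only free hydroxyls, so one alkylation with a primary prenyl halide serves both. The forward step has to break the O5–H···O4 chelate.

8 to 6. The C2'–CH2 bond is cut, and the tertiary carbon of the same C5 unit is reattached to O3'. C2' is ortho to O3', so a single [3,3] shift with allyl inversion delivers a normal prenyl group from a 1,1-dimethylallyl ether. C2' must be filled first, because otherwise the later relay would stop there. The forward step relies on C2' being the only ortho carbon that bears hydrogen.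

6 to 2 and 5. The O3'–C(tertiary) bond is cut. A tertiary allyl aryl ether cannot be made by direct displacement, so a π-allyl metal electrophile is called for. The forward step needs attack at the substituted allyl terminus and O3' in preference to O5.

5 to 3. The carbonate C–O bond is cut, leading back to a commercial tertiary allylic alcohol.

2 to 1. The three acetal O–CH2 bonds are cut, leading back to the commercial pentahydroxyflavone. The cut rests on the acidity order of the five hydroxyls. The forward alkylation must stop after three groups.

**Other disconnections considered**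

Alternative 1: (the first that comes to mind) The C2–C3 and O1–C2 bonds are cut.
- Forward route: Claisen–Schmidt condensation of the prenylated acetophenone A1 with the diprenylated aldehyde A2 gives the chalcone A3. The key step is an Algar–Flynn–Oyamada oxidative cyclisation (H2O2, NaOH) that closes O1–C2 and installs the 3-OH.
- Steric ground: in A3 ring B is twisted out of the enone plane, and its two ortho chains cover both faces of the β-carbon, which is exactly where the phenoxide has to open the epoxide.
- Electronic ground: the alkoxy group ortho to the carbonyl (the future O5) additionally favours attack at the α-carbon and five-membered closure.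
- Step economy: A1 and A2 each need their own prenylation sequences. The hindered bond is made with all the bulk in place, and the step count should be about twice that of the chosen plan.

Alternative 2: The C2–C1' bond is cut.
- Forward route: Suzuki–Miyaura coupling of the 2-iodochromone A4 with the arylboronate A5.
- Mechanistic ground: transmetalation of an electron-rich boronate with two ortho alkyl groups is slow, so protodeboronation competes. An aryl–palladium species flanked by two allylic chains can also insert or shift the double bonds.
- Step economy: A4 requires metalation of a base-sensitive chromone plus its own C8 prenylation, and A5 leaves the whole ring B substitution problem unsolved.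

Alternative 3: The C1'–C2' and C5'–C6' bonds are cut, so ring B is made from acyclic parts.
- Forward route: Diels–Alder reaction of the 2-alkynylchromone A6 with the 2,3-bis(silyloxy)diene A7, followed by dehydrogenation.
- Attraction: the crowded axis is never formed under crowding, and all five substituents are set at once.
- Grounds against: the alkyne is internal, only vinylogously activated, and further deactivated by O3. The orientation rests on the weak directing effect of one alkyl terminus. The doubly activated CH2 of the skipped enyne in A6 is prone to prototropic shift at the temperature needed.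
- Step economy: both partners need multistep syntheses, so the count should exceed twice that of the chosen plan.

Key step: step 6

Assumption: quercetin (1) is taken as a commercial bulk chemical, so no ring of the flavonol core has to be built; flavonoid numbering is used, prenyl = 3-methylbut-2-en-1-yl, MOM = methoxymethyl.

**Steps**

Step 1
Reactants: 1 quercetin (3,5,7,3',4'-pentahydroxyflavone)
Product: 2 3,7,4'-tris-O-(methoxymethyl)quercetin (5-OH and 3'-OH free)
Conditions: MOMCl (3.1 equiv), K2CO3 (3.3 equiv), acetone, 0 °C to rt
Reagents that add atoms: chloromethyl methyl ether (MOMCl), COCCl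
Why: Williamson-type O-alkylation under acidity control: the 7-OH and 4'-OH (both para-conjugated with C4=O) and the enolic 3-OH are ionised first and should be alkylated first. The 3'-OH (meta to C2, poorer phenoxide) and the chelated 5-OH should stay free when the reagent is limited to three equivalents.

Step 2
Reactants: 3 2-methylbut-3-en-2-ol
Product: 5 tert-butyl 2-methylbut-3-en-2-yl carbonate, via lithium 2-methylbut-3-en-2-olate 4 (not isolated)
Conditions: n-BuLi, THF, −78 °C; Boc2O, −78 °C to rt; H2O
Reagents that add atoms: di-tert-butyl dicarbonate (Boc2O), CC(C)(C)OC(=O)OC(=O)OC(C)(C)C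
Why: Acylation of an alkoxide by a dicarbonate: the tertiary alkoxide 4 attacks Boc2O and tert-butyl carbonate anion leaves. Nothing in 3 competes.

Step 3
Reactants: 2 3,7,4'-tris-O-(methoxymethyl)quercetin; 5 tert-butyl 2-methylbut-3-en-2-yl carbonate
Product: 6 3'-O-(2-methylbut-3-en-2-yl)-3,7,4'-tris-O-(methoxymethyl)quercetin (1,1-dimethylallyl ether at O3', 5-OH free)
Conditions: Pd(PPh3)4 (5 mol %), THF, 0 °C
Reagents that add atoms: none
Why: Tsuji–Trost decarboxylative O-allylation: zerovalent palladium ionises 5, CO2 is lost, and the released tert-butoxide deprotonates the 3'-OH. Phenoxides attack the 1,1-dimethyl-π-allyl complex kinetically at its substituted terminus, which gives the tertiary ether at low temperature. The chelated 5-OH should not be ionised by one equivalent of base.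

Step 4
Reactants: 6 3'-O-(2-methylbut-3-en-2-yl)-3,7,4'-tris-O-(methoxymethyl)quercetin
Product: 8 2'-prenyl-3,7,4'-tris-O-(methoxymethyl)quercetin (3'-OH and 5-OH free), via ring B C2' ortho-dienone 7 (not isolated)
Conditions: toluene, 110 °C, argon
Reagents that add atoms: none
Why: Aromatic ortho-Claisen rearrangement: of the two carbons ortho to O3' only C2' bears hydrogen, so dienone 7 enolises irreversibly, while a shift to C4' is reversible. Allyl inversion turns the 1,1-dimethylallyl ether into a normal prenyl group. Tertiary allyl aryl ethers rearrange at this moderate temperature.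

Step 5
Reactants: 8 2'-prenyl-3,7,4'-tris-O-(methoxymethyl)quercetin
Product: 9 5,3'-bis-O-prenyl-2'-prenyl-3,7,4'-tris-O-(methoxymethyl)quercetin
Conditions: prenyl bromide (3 equiv), K2CO3, DMF, 50 °C
Reagents that add atoms: prenyl bromide (1-bromo-3-methylbut-2-ene), CC(C)=CCBr
Why: Double Williamson ether synthesis at the only two free hydroxyls, where displacement at the primary carbon gives the linear ethers. Excess reagent in warm DMF is needed to break the O5–H···O4 chelate, and the MOM ethers are inert to carbonate.

Step 6
Reactants: 9 5,3'-bis-O-prenyl-2'-prenyl-3,7,4'-tris-O-(methoxymethyl)quercetin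
Product: 15 8,2',6'-triprenyl-3,7,4'-tris-O-(methoxymethyl)quercetin, via ring A C6 ortho-dienone 10 (not isolated), via ring A C8 para-dienone 11 (not isolated), via 8-prenyl 3'-O-prenyl ether 12 (not isolated), via ring B C4' ortho-dienone 13 (not isolated), via ring B C6' para-dienone 14 (not isolated)
Conditions: Eu(fod)3 [tris(6,6,7,7,8,8,8-heptafluoro-2,2-dimethyloctane-3,5-dionato)europium] (20 mol %), NaHCO3, 1,2-dichlorobenzene, 90 °C, then 175 °C, argon
Reagents that add atoms: none
Why: Each aryl prenyl ether undergoes an aromatic Claisen [3,3] shift to an ortho carbon (O5 to C6 giving 10; O3' to C4' giving 13, or equally to C2'), a Cope [3,3] shift then passes the 1,1-dimethylallyl group on to the para carbon (11, 14), and enolisation to 12 and 15 makes each relay irreversible. The two allyl inversions cancel, so both chains arrive as normal prenyl groups bound through CH2. The closest known reaction type is the para-Claisen (Claisen–Cope) rearrangement of 2,6-disubstituted aryl allyl ethers and of 5-O-prenyl flavonoids promoted by Eu(fod)3; here it is only run twice in one molecule. No ring is closed and no stereocentre survives, since the sp3 carbons of 10, 11, 13 and 14 are transient and racemic. In ring A the step needs C8 over C6: C4a is a fusion carbon, so the first shift can only reach C6, and the Cope shift should outrun enolisation of 10 because the medium is aprotic and buffered and because the quaternary carbon is squeezed between C5=O and the C7 acetal. Chelation of trivalent europium by O4 and O5 polarises the O5–CH2 bond, so this arm should already move at 90 °C. In ring B both ortho carbons are blocked (prenyl at C2', OMOM at C4'), neither ortho-dienone can enolise, both funnel to the single para carbon C6', and C5' is out of reach of any [3,3] path. The crowding around C2–C1' thus arises only in the last C–C bond formation, by an intramolecular suprafacial transfer over the face of ring B that needs no external reagent to enter the shielded pocket.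

Step 7
Reactants: 15 8,2',6'-triprenyl-3,7,4'-tris-O-(methoxymethyl)quercetin
Product: 16 petalostemumol G (8,2',6'-triprenylquercetin)
Conditions: HCl (cat.), MeOH, 45 °C, argon
Reagents that add atoms: none
Why: Acid-catalysed transacetalisation of the three MOM ethers to dimethoxymethane. A catalytic amount of acid, moderate temperature and short contact should keep the prenyl chains next to O7 and O3' from Markovnikov protonation and chroman closure. Argon protects the liberated catechol.

**Compound list**

1 | quercetin | O=c1c(O)c(-c2ccc(O)c(O)c2)oc2cc(O)cc(O)c12 | starting material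
2 | 3,7,4'-tris-O-(methoxymethyl)quercetin | COCOc1ccc(cc1O)-c1oc2cc(OCOC)cc(O)c2c(=O)c1OCOC | intermediate
3 | 2-methylbut-3-en-2-ol | C=CC(C)(C)O | starting material
4 | lithium 2-methylbut-3-en-2-olate (not isolated) | [Li+].[O-]C(C)(C)C=C | intermediate
5 | tert-butyl 2-methylbut-3-en-2-yl carbonate | C=CC(C)(C)OC(=O)OC(C)(C)C | intermediate
6 | 3'-O-(2-methylbut-3-en-2-yl)-3,7,4'-tris-O-(methoxymethyl)quercetin | C=CC(C)(C)Oc1cc(ccc1OCOC)-c1oc2cc(OCOC)cc(O)c2c(=O)c1OCOC | intermediate
7 | ring B C2' ortho-dienone (C3'=O, C2' sp3 bearing H and prenyl; racemic, not isolated) | CC(C)=CCC1C(=O)C(OCOC)=CC=C1-c1oc2cc(OCOC)cc(O)c2c(=O)c1OCOC | intermediate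
8 | 2'-prenyl-3,7,4'-tris-O-(methoxymethyl)quercetin | CC(C)=CCc1c(O)c(OCOC)ccc1-c1oc2cc(OCOC)cc(O)c2c(=O)c1OCOC | intermediate
9 | 5,3'-bis-O-prenyl-2'-prenyl-3,7,4'-tris-O-(methoxymethyl)quercetin | CC(C)=CCOc1c(CC=C(C)C)c(ccc1OCOC)-c1oc2cc(OCOC)cc(OCC=C(C)C)c2c(=O)c1OCOC | intermediate
10 | ring A C6 ortho-dienone (C5=O, C6 sp3 bearing H and 1,1-dimethylallyl; racemic, not isolated) | O=C1C(C(C)(C)C=C)C(OCOC)=CC2=C1C(=O)C(OCOC)=C(O2)c1ccc(OCOC)c(OCC=C(C)C)c1CC=C(C)C | intermediate
11 | ring A C8 para-dienone (C5=O, C8 sp3 bearing H and prenyl; racemic, not isolated) | O=C1C=C(OCOC)C(CC=C(C)C)C2=C1C(=O)C(OCOC)=C(O2)c1ccc(OCOC)c(OCC=C(C)C)c1CC=C(C)C | intermediate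
12 | 8,2'-diprenyl-3'-O-prenyl-3,7,4'-tris-O-(methoxymethyl)quercetin (5-OH free, not isolated) | CC(C)=CCOc1c(CC=C(C)C)c(ccc1OCOC)-c1oc2c(CC=C(C)C)c(OCOC)cc(O)c2c(=O)c1OCOC | intermediate
13 | ring B C4' ortho-dienone (C3'=O, C4' sp3 bearing OMOM and 1,1-dimethylallyl; racemic, not isolated) | C=CC(C)(C)C1(OCOC)C=CC(=C(CC=C(C)C)C1=O)-c1oc2c(CC=C(C)C)c(OCOC)cc(O)c2c(=O)c1OCOC | intermediate
14 | ring B C6' para-dienone (C3'=O, C6' sp3 bearing H and prenyl; racemic, not isolated) | CC(C)=CCC1C=C(OCOC)C(=O)C(CC=C(C)C)=C1-c1oc2c(CC=C(C)C)c(OCOC)cc(O)c2c(=O)c1OCOC | intermediate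
15 | 8,2',6'-triprenyl-3,7,4'-tris-O-(methoxymethyl)quercetin | CC(C)=CCc1cc(OCOC)c(O)c(CC=C(C)C)c1-c1oc2c(CC=C(C)C)c(OCOC)cc(O)c2c(=O)c1OCOC | intermediate
16 | petalostemumol G | CC(C)=CCc1cc(O)c(O)c(CC=C(C)C)c1-c1oc2c(CC=C(C)C)c(O)cc(O)c2c(=O)c1O | target

**Step count and least certain steps**

Total step count: 7. Longest linear sequence: 6 (steps 1, 3, 4, 5, 6, 7).

Step 6 (key step).
- What may go wrong: the ring A ortho-dienone may enolise before the Cope shift, which would strand the chain at C6 in its inverted form. The hindered ring B ether may also fragment thermally (retro-ene loss of the C5 unit) in the hotter stage. Both risks arise because the two arms have different thermal windows and the first-formed phenol must survive the second stage.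
- Fallback, from 8 to 16: the two relays are decoupled and each ring gets its own promoter.
  - One equivalent of prenyl bromide (K2CO3, acetone, rt) touches only the unchelated O3' of 8 and gives the 3'-O-prenyl ether F1.
  - A purely thermal para-Claisen rearrangement (N,N-diethylaniline, 190 °C) gives the 2',6'-diprenyl phenol F2.
  - O3' is masked (MOMCl, K2CO3) to give the tetrakis-MOM ether F3.
  - Forced alkylation of O5 (prenyl bromide, K2CO3, DMF, 50 °C) gives the 5-O-prenyl ether F4.
  - The ring A relay alone (Eu(fod)3, NaHCO3, chlorobenzene, 85 °C) gives the 8-prenyl tetrakis-MOM ether F5.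
  - Acid methanolysis as in step 7 leads to 16.

Step 1.
- What may go wrong: alkylation may run past or stop short of three groups, and O3 and O3' may be confused, because the acidity gap between these two sites is the smallest of the series.
- Fallback, from 1 to 2: the catechol is tied up first.
  - Ph2CCl2 (diphenyl ether, 175 °C) gives the 3',4'-O-diphenylmethylene ketal F6.
  - MOMCl and K2CO3 (two equivalents) give the 3,7-bis-MOM ketal F7.
  - Hydrogenolysis (H2, Pd/C, THF–EtOH, possible because no prenyl group is present yet) gives the 3,7-bis-MOM catechol F8.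
  - One equivalent of MOMCl and K2CO3 at 0 °C then reacts at the more acidic, para-conjugated O4' to give 2.

Step 3.
- What may go wrong: zerovalent palladium may re-ionise the kinetic tertiary ether, which would drift to the linear ether, and the electron-rich ring A may be C-allylated.
- Fallback, from 2 to 6: the tertiary C–O bond is made at the alkyne oxidation level. Copper-catalysed propargylic etherification with 3-chloro-3-methylbut-1-yne (CuCl2 cat., DBU, MeCN, 0 °C) gives the 1,1-dimethylpropargyl ether F9. Semihydrogenation (H2, Pd/CaCO3 poisoned with Pb(OAc)2, quinoline) gives 6.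

Step 7.
- What may go wrong: a prenyl alkene may be protonated and captured by the neighbouring O7 or O3' (chroman closure) as soon as these phenols are set free in acid.
- Fallback, from 15 to 16: aprotic acetal-to-silyl exchange. Excess TMSOTf with 2,2'-bipyridyl (CH2Cl2, 0 °C) converts the aryl MOM ethers into aryl silyl ethers and silylates the two free phenols, giving the pentakis(trimethylsilyl) ether F10. Water or KF in MeOH at rt releases 16 without any Brønsted acid.

**Further compounds**

F1 | step 6 | 2'-prenyl-3'-O-prenyl-3,7,4'-tris-O-(methoxymethyl)quercetin | CC(C)=CCOc1c(CC=C(C)C)c(ccc1OCOC)-c1oc2cc(OCOC)cc(O)c2c(=O)c1OCOC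
F2 | step 6 | 2',6'-diprenyl-3,7,4'-tris-O-(methoxymethyl)quercetin | CC(C)=CCc1cc(OCOC)c(O)c(CC=C(C)C)c1-c1oc2cc(OCOC)cc(O)c2c(=O)c1OCOC
F3 | step 6 | 2',6'-diprenyl-3,7,3',4'-tetrakis-O-(methoxymethyl)quercetin | CC(C)=CCc1cc(OCOC)c(OCOC)c(CC=C(C)C)c1-c1oc2cc(OCOC)cc(O)c2c(=O)c1OCOC
F4 | step 6 | 5-O-prenyl-2',6'-diprenyl-3,7,3',4'-tetrakis-O-(methoxymethyl)quercetin | CC(C)=CCc1cc(OCOC)c(OCOC)c(CC=C(C)C)c1-c1oc2cc(OCOC)cc(OCC=C(C)C)c2c(=O)c1OCOC
F5 | step 6 | 8,2',6'-triprenyl-3,7,3',4'-tetrakis-O-(methoxymethyl)quercetin | CC(C)=CCc1cc(OCOC)c(OCOC)c(CC=C(C)C)c1-c1oc2c(CC=C(C)C)c(OCOC)cc(O)c2c(=O)c1OCOC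
F6 | step 1 | 3',4'-O-(diphenylmethylene)quercetin | O=c1c(O)c(-c2ccc3OC(c4ccccc4)(c4ccccc4)Oc3c2)oc2cc(O)cc(O)c12
F7 | step 1 | 3',4'-O-(diphenylmethylene)-3,7-bis-O-(methoxymethyl)quercetin | COCOc1cc(O)c2c(=O)c(OCOC)c(-c3ccc4OC(c5ccccc5)(c5ccccc5)Oc4c3)oc2c1
F8 | step 1 | 3,7-bis-O-(methoxymethyl)quercetin | COCOc1cc(O)c2c(=O)c(OCOC)c(-c3ccc(O)c(O)c3)oc2c1
F9 | step 3 | 3'-O-(2-methylbut-3-yn-2-yl)-3,7,4'-tris-O-(methoxymethyl)quercetin | C#CC(C)(C)Oc1cc(ccc1OCOC)-c1oc2cc(OCOC)cc(O)c2c(=O)c1OCOC
F10 | step 7 | 8,2',6'-triprenylquercetin pentakis(trimethylsilyl) ether | CC(C)=CCc1cc(O[Si](C)(C)C)c(O[Si](C)(C)C)c(CC=C(C)C)c1-c1oc2c(CC=C(C)C)c(O[Si](C)(C)C)cc(O[Si](C)(C)C)c2c(=O)c1O[Si](C)(C)C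
A1 | alternative 1 | 2-hydroxy-4,6-bis(methoxymethoxy)-3-prenylacetophenone | CC(=O)c1c(O)c(CC=C(C)C)c(OCOC)cc1OCOC
A2 | alternative 1 | 3,4-bis(methoxymethoxy)-2,6-diprenylbenzaldehyde | O=Cc1c(CC=C(C)C)cc(OCOC)c(OCOC)c1CC=C(C)C
A3 | alternative 1 | (E)-chalcone from A1 and A2 | O=C(/C=C/c1c(CC=C(C)C)cc(OCOC)c(OCOC)c1CC=C(C)C)c1c(O)c(CC=C(C)C)c(OCOC)cc1OCOC
A4 | alternative 2 | 2-iodo-3,5,7-tris(methoxymethoxy)-8-prenylchromone | COCOc1cc(OCOC)c2c(=O)c(OCOC)c(I)oc2c1CC=C(C)C
A5 | alternative 2 | 3,4-bis(methoxymethoxy)-2,6-diprenylphenylboronic acid pinacol ester | CC(C)=CCc1cc(OCOC)c(OCOC)c(CC=C(C)C)c1B1OC(C)(C)C(C)(C)O1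
A6 | alternative 3 | 3,5,7-tris(methoxymethoxy)-2-(5-methylhex-4-en-1-ynyl)-8-prenylchromone | COCOc1cc(OCOC)c2c(=O)c(OCOC)c(C#CCC=C(C)C)oc2c1CC=C(C)C
A7 | alternative 3 | (3Z)-7-methyl-2,3-bis(trimethylsilyloxy)octa-1,3,6-triene | C=C(O[Si](C)(C)C)/C(O[Si](C)(C)C)=C/CC=C(C)C
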